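At late times the earlier runs already differed: by 20.0 min north held Sub at 26.9%, less than west's 33.9%, and north had the larger charge of Ptn. North's Sub2 stood at 47.4% at that time, and I took [Ptn] as the concentration that set the order of the rate.

| setting | west | north | flask |
|---|---|---|---|
| Sub | 0.050 M | 0.050 M | 0.050 M |
| Sub2 | 0.050 M | 0.050 M | 0.050 M |
| Ptn | 0.028 M | 0.041 M | 0.0550 M |
| Oth2 | 0.25 mM | 0.25 mM | 0.25 mM |
| Oth | 0.14 mM | 0.14 mM | 0.14 mM |
| remark | run made earlier | run made earlier |  |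
| time |  |  | 15 min |

| run | time / min | Sub / % | Sub2 / % |
|---|---|---|---|
| west | 4.00 | 45.6 | 49.0 |
| west | 8.00 | 42.7 | 47.9 |
| west | 10.0 | 40.4 | 48.8 |
| west | 15.0 | 36.6 | 48.6 |
| west | 20.0 | 33.9 | 48.8 |
| north | 1.50 | 48.7 | 50.7 |
| north | 5.00 | 41.7 | 50.7 |
| north | 8.00 | 38.2 | 49.2 |
| north | 12.0 | 33.2 | 48.5 |
| north | 20.0 | 26.9 | 47.4 |

(readings scatter by 0.5 percentage points)

- Kat is single-handed; Sub and Sub2 are mirror images of each other, charged as a racemate, each of them at the stated concentration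
- an excess is the difference of the two amounts in percent of their sum
- an excess is below zero if the other one leads

* part of the Sub and Sub2 charged together that has reacted at 15 min
* excess of Tgt over Tgt2 in the product at 15 min
* excess of Sub2 over Sub among what is left of the two at 15 min

I counted one Ptn lost per Sub or Sub2 lost. Then I took the logarithm of Sub's start over its last reading and divided by the time and by the mean of [Ptn] at start and end. This is a pseudo-first-order constant of Sub per [Ptn]. North gave 1.10 L mol⁻¹ min⁻¹ and west 1.00 L mol⁻¹ min⁻¹. I carried their mean, the Ptn constant, 1.05 L mol⁻¹ min⁻¹.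

For the flask I held Sub2 at north's last reading. With [Ptn] held at its charge, I reckoned Sub at 21.0%, my bound from below. That reckoned loss put Ptn at 0.0234 M, and with [Ptn] held there I reckoned Sub at 34.6%, my bound from above. Each bound gave the other's end value for a mean [Ptn], which tightened Sub to 24.2% and 26.9%. So I put c from 25.7% to 28.4%, and eS from 27.5% to 32.4%.

The forecast said “I take about 1.2 for the flask”, where I held 1.05 L mol⁻¹ min⁻¹. It gave c 28%, eP 80% and eS 31%, and its c and eS fell inside my bracket.

The flask gave c 27.1%, eP 81.3% and eS 30.0%.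

    Kat + Sub ⇌ Kat.Sub (K = 21.0 L mol⁻¹, k = 625 L mol⁻¹ s⁻¹)
    Kat + Sub2 ⇌ Kat.Sub2 (K = 63.2 L mol⁻¹, k = 1160 L mol⁻¹ s⁻¹)
    Ptn + Kat.Sub → Kat + Tgt (k = 49.0 L mol⁻¹ s⁻¹)
    Ptn + Kat.Sub2 → Kat + Tgt2 (k = 1.18 L mol⁻¹ s⁻¹)
    Kat + Oth → Kat.Oth (k = 645 L mol⁻¹ s⁻¹)
    Oth2 → Kat (k = 0.00782 s⁻¹)

Reckoned the same way, the flask's Ptn constant was 1.08 L mol⁻¹ min⁻¹. A second flask charged with 0.22 M of Ptn, ending with Sub at 2.38% and Ptn at 72.8% of its charge, gave 1.07 L mol⁻¹ min⁻¹. In the flask at 15.0 min, Kat.Sub2 held 29.2% of the catalyst and Kat.Sub 5.00%. Even so, in the flask at that time, Ptn was used through Kat.Sub 7.1 times as fast as through Kat.Sub2.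

(The runs are calculated with constants of no real substance; the scatter is artificial.)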